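At the reading time of 15 min, each flask stands somewhere on its curve of E, and the place can be gauged by how many doublings the early growth rate of E would fit into that time, a yardstick drawn from the start of the run and not a count of doublings that happen. In both earlier runs E climbs faster the more of it stands, which suggests autocatalysis.

| setting | teal | violet | elm | cedar | maple | oak |
|---|---|---|---|---|---|---|
| G | 0.15 M | 0.60 M | 0.30 M | 0.30 M | 0.30 M | 0.30 M |
| D | 0.90 M | 0.90 M | 0.900 M | 0.900 M | 0.900 M | 0.900 M |
| temperature | 6 °C | 31 °C | −5 °C | 10 °C | 25 °C | 40 °C |
| remark | run made earlier | run made earlier |  |  |  |  |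
| time |  |  | 15 min | 15 min | 15 min | 15 min |

| run | time / min | E / % |
|---|---|---|
| teal | 2.50 | 1.4 |
| teal | 5.00 | 3.2 |
| teal | 6.00 | 4.8 |
| teal | 8.00 | 8.1 |
| teal | 12.0 | 17.4 |
| violet | 0.250 | 1.2 |
| violet | 0.417 | 2.9 |
| violet | 0.833 | 12.3 |
| violet | 1.50 | 41.6 |
| violet | 3.00 | 79.0 |

(readings scatter by 0.3 percentage points)

* the flask that comes out highest in amount of E, in percent of the G charged, or "all alike" when all lie within 1.5 percentage points (elm / cedar / maple / oak / all alike)
* E at the end, in percent of the G charged, elm
* E at the end, in percent of the G charged, cedar
* E at the end, in percent of the G charged, maple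
* E at the end, in percent of the G charged, oak

Which numbers must be known well? [D] is charged alike, 0.90 M in the runs and 0.900 M in the flasks, so the early rates compare at one charge of D, but the readings show E and not D, and what becomes of D during a run stands unread and has to be watched. A factor of two in the first seed of E moves a curve by one doubling on this yardstick. Teal and violet change [G] and temperature together, so the order of the growth in G has to be assumed, and it is reckoned both ways below.

Growth rate, the slope of ln E against time, teal: 0.215 min⁻¹; violet: 3.47 min⁻¹

Slope of ln(rate per [G]) with temperature: 0.0559 K⁻¹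

Growth proportional to [G] puts cedar at 11.6 on the yardstick, while growth independent of [G] puts it at 7.25, fewer, and this gap of 4.37 is wider than the one doubling of the seed. My own reckoning takes the proportional case.

Yardstick: elm 5.02, cedar 11.6, maple 26.9, oak 62.2

Violet at 41.6%: 7.52

The maple figure is the growth number, the doublings that the early growth rate would fit into the reading time; it is an extrapolation of that rate and not doublings that happen. By this reckoning elm is read below violet's number, and cedar, maple and oak beyond it.

The forecast gives elm 9%, cedar 65%, maple 99% and oak 100%, with oak highest, and calls the two warm flasks “essentially complete, barring unseen loss of E at high temperature”.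

The flasks give elm 13.8%, cedar 86.4%, maple 96.1% and oak 69.3%, so maple stands highest.

    G + D + J → E + 2 J (k = 0.0870 L² mol⁻² s⁻¹, Ea = 42.0 kJ mol⁻¹)
    G + D → E + J (k = 3.50 × 10⁻⁴ L mol⁻¹ s⁻¹, Ea = 54.0 kJ mol⁻¹)
    D → Q (k = 0.00190 s⁻¹, Ea = 77.0 kJ mol⁻¹)
    (constants at 25 °C)

Maple, at growth number 26.9, holds E 96.1% with D 7.92% of its charge left. Oak has the larger number, yet holds E 68.9% at 7.50 min and 69.3% at 15.0 min, with D, its limiting reagent, down to 0.431% and then 0%, G 30.7% and Q 0.692 M. The neighbour, maple charged with 0.075 M of G, a quarter of the charge, has a growth number of 6.72, below violet's 7.52, and reads E 39.1% with G 60.9% and D 17% left.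

(Readings and results come from a simulation with made-up constants; the scatter is artificial.)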